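**Plan**
- Retrosynthetic cuts, in order: the epoxide oxygen (C1/C10); the acyl C–O bond at C8; lactone carbon C12 (a CO insertion between the C6 oxygen and a C7 ethynyl group); C8–C9 and C10–C1 (the ynoate unit C9–C10–C14 inserted into the C8–C1 bond of a cyclooctenone); C3–C4 and C5–C6 (the propiolate unit C4–C5–C15 inserted into the C3–C6 bond of a cyclohexanone); C7–C11.
- Forward: cyclohexenone ketal → conjugate alkynylation → cis-cyclooctene by a first two-carbon ring expansion → ten-membered ring by a second two-carbon ring expansion → C8 ester → α-methylene lactone by cyclocarbonylation → epoxide.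
- Enabling feature: the array C8(O)–C9H2–C10(C14)=C1 with an E olefin β,γ to the oxygenated C8. With C8 as a ketone this is the retron of the 4π ring opening of a 1-silyloxybicyclo[6.2.0]dec-9-ene, i.e. a cyclobutene C8–C9=C10–C1 fused on the eight-membered ring C1–C8. The Z C4=C5 olefin can already sit in that eight-membered ring.
- Stereochemistry: C7 from a catalytic asymmetric conjugate alkynylation; C6–O anti to C7; C3 and C8 from oxazaborolidine reductions; E-C1=C10 from donor-outward torquoselectivity of the cis-fused cyclobutene; epoxide face from peripheral attack; C2' from (S)-2-methylbutanoic acid.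

Key step: step 10

Remark: intermediates are named with the atom numbers and α/β faces of the target (ring C1–C10, lactone carbons C11–C13, C14 on C10, C15 on C4; TBS = tert-butyldimethylsilyl, TBSO = its ether). The ligand enantiomer in step 1 is to be chosen as the one that gives the 7R adduct.

Step 1
Reactants: 1 1,4-dioxaspiro[4.5]dec-6-en-8-one; 2 ethynyl(trimethyl)silane
Product: 5 tert-butyl(dimethyl){[(6R)-6-[(trimethylsilyl)ethynyl]-1,4-dioxaspiro[4.5]dec-7-en-8-yl]oxy}silane, via alkynylalane 3 (not isolated), via aluminium enolate 4 (not isolated)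
Conditions: 2, AlMe3, Et3N (10 mol %), toluene, 60 °C; then 1, Ni(acac)2 (5 mol %), C2-symmetric 2,2'-(propane-2,2-diyl)bis(4-phenyl-4,5-dihydrooxazole) (6 mol %) of the handedness required for 5, t-BuOMe, 0 °C; then TBSOTf, −40 → 0 °C
Reagents that add atoms: tert-butyldimethylsilyl trifluoromethanesulfonate (TBSOTf), CC(C)(C)[Si](C)(C)OS(=O)(=O)C(F)(F)F
Why: Nickel-catalysed enantioselective 1,4-addition of the dimethylalkynylalane 3 to a cyclohexenone should set C7 by catalyst control at the neopentyl β-carbon, which the slender alkynyl group can still reach, and O-silylation of the aluminium enolate 4 locks the C3=C6 enol ether regiochemistry that no later enolisation of the ketone could deliver.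

Step 2
Reactants: 5 tert-butyl(dimethyl){[(6R)-6-[(trimethylsilyl)ethynyl]-1,4-dioxaspiro[4.5]dec-7-en-8-yl]oxy}silane; 6 methyl prop-2-ynoate
Product: 8 methyl 3-oxo-8,8-ethylenedioxy-7β-[(trimethylsilyl)ethynyl]cyclooct-5-ene-4-carboxylate, via cyclobutene 7 (not isolated)
Conditions: HN(SO2CF3)2 (2 mol %), CH2Cl2, −78 °C; then HF·pyridine, pyridine, THF, 0 °C → rt
Reagents that add atoms: none
Why: A triflimide-catalysed stepwise [2+2] cycloaddition of a silyl enol ether with a propiolate (Mukaiyama–Michael addition of C6 to the ynoate terminus, then closure of the allenoate on the C3 oxocarbenium ion) should give the donor–acceptor cyclobutene 7, and desilylation then triggers retro-aldol (4π) cleavage of the C3–C6 bond to the two-carbon ring-expanded β-keto ester, the vinylogous ester anion relaxing to the cis C5=C6 olefin that an eight-membered ring demands; C7 is untouched and no new lasting stereocentre arises.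

Step 3
Reactants: 8 methyl 3-oxo-8,8-ethylenedioxy-7β-[(trimethylsilyl)ethynyl]cyclooct-5-ene-4-carboxylate
Product: 10 methyl 6α-hydroxy-3-oxo-8,8-ethylenedioxy-7β-[(trimethylsilyl)ethynyl]cyclooct-4-ene-4-carboxylate, via eight-ring dienol ether 9 (not isolated)
Conditions: TBSOTf, Et3N, CH2Cl2, −78 → 0 °C; then mCPBA, NaHCO3, CH2Cl2, −20 °C; then HF·pyridine, pyridine, THF, 0 °C
Reagents that add atoms: 3-chloroperoxybenzoic acid (mCPBA), OOC(=O)c1cccc(Cl)c1
Why: O-Silylation of the β-keto ester gives the extended 1-silyloxy-1,3-diene 9, and its vinylogous Rubottom oxidation (as in the peracid γ-hydroxylation of dienol ethers) should occur at the C5=C6 bond, the ester-bearing C3=C4 bond being deactivated, from the face opposite the neighbouring C7 alkynyl group, so that the new C6 hydroxyl is trans to C7 (6α, 6R).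

Step 4
Reactants: 10 methyl 6α-hydroxy-3-oxo-8,8-ethylenedioxy-7β-[(trimethylsilyl)ethynyl]cyclooct-4-ene-4-carboxylate
Product: 11 methyl 3β,6α-dihydroxy-8,8-ethylenedioxy-7β-[(trimethylsilyl)ethynyl]cyclooct-4-ene-4-carboxylate
Conditions: (R)-1-methyl-3,3-diphenyltetrahydro-1H,3H-pyrrolo[1,2-c][1,3,2]oxazaborole (20 mol %), catecholborane, toluene, −78 °C
Reagents that add atoms: none
Why: Corey–Bakshi–Shibata reduction with the (R)-oxazaborolidine should deliver hydride 1,2 to the enone carbonyl with the alkenyl carbon C4 as the large and the C2 methylene as the small group, which gives the 3S (3β) allylic alcohol by reagent control.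

Step 5
Reactants: 11 methyl 3β,6α-dihydroxy-8,8-ethylenedioxy-7β-[(trimethylsilyl)ethynyl]cyclooct-4-ene-4-carboxylate
Product: 12 4-(hydroxymethyl)-8,8-ethylenedioxy-7β-[(trimethylsilyl)ethynyl]cyclooct-4-ene-3β,6α-diol
Conditions: iBu2AlH (6 equiv), CH2Cl2, −78 → −20 °C; aqueous potassium sodium tartrate work-up
Reagents that add atoms: none
Why: Diisobutylaluminium hydride reduction of the conjugated methyl ester to the primary allylic alcohol (C15) should proceed at low temperature without touching ketal, silylalkyne or olefin; no stereocentre is formed.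

Step 6
Reactants: 12 4-(hydroxymethyl)-8,8-ethylenedioxy-7β-[(trimethylsilyl)ethynyl]cyclooct-4-ene-3β,6α-diol
Product: 13 3β,6α-bis(TBSO)-4-(TBSOCH2)-8,8-ethylenedioxy-7β-[(trimethylsilyl)ethynyl]cyclooct-4-ene
Conditions: TBSCl, imidazole, 4-(dimethylamino)pyridine (cat.), DMF, rt
Reagents that add atoms: tert-butyldimethylsilyl chloride (TBSCl), CC(C)(C)[Si](C)(C)Cl
Why: Standard silylation (silyl chloride, imidazole) protects the two secondary allylic hydroxyls and the primary one in a single operation, so that only the C8 carbonyl remains to be unmasked.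

Step 7
Reactants: 13 3β,6α-bis(TBSO)-4-(TBSOCH2)-8,8-ethylenedioxy-7β-[(trimethylsilyl)ethynyl]cyclooct-4-ene
Product: 14 3β,6α-bis(TBSO)-4-(TBSOCH2)-7β-[(trimethylsilyl)ethynyl]cyclooct-4-en-8-one
Conditions: pyridinium p-toluenesulfonate (cat.), acetone/H2O, 40 °C
Reagents that add atoms: water, O
Why: Mild acid-catalysed hydrolysis of the dioxolane (deketalisation) should free the C8 ketone while the silyl ethers and the alkynylsilane stay in place and the β-silyloxy ketone is not driven to eliminate.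

Step 8
Reactants: 14 3β,6α-bis(TBSO)-4-(TBSOCH2)-7β-[(trimethylsilyl)ethynyl]cyclooct-4-en-8-one
Product: 15 3β,6α,8-tris(TBSO)-4-(TBSOCH2)-7β-[(trimethylsilyl)ethynyl]cycloocta-1(8),4-diene
Conditions: LiN(iPr)2, THF, −78 °C; then TBSCl, HMPA, −78 → 0 °C
Reagents that add atoms: tert-butyldimethylsilyl chloride (TBSCl), CC(C)(C)[Si](C)(C)Cl
Why: Kinetic enolate formation with the hindered lithium amide should remove a proton from the unhindered C1 methylene and not from the tertiary C7–H flanked by the alkynyl and silyloxy-bearing carbons, and O-silylation gives the C8=C1 enol ether, which is necessarily cis in the eight-membered ring.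

Step 9
Reactants: 16 but-2-ynoic acid; 17 3-bromoprop-1-ene
Product: 18 prop-2-en-1-yl but-2-ynoate
Conditions: K2CO3, DMF, rt
Reagents that add atoms: none
Why: Carboxylate O-alkylation (SN2) with allyl bromide gives the ynoate as an allyl ester, which can later be removed with zerovalent palladium under neutral conditions.

Step 10
Reactants: 15 3β,6α,8-tris(TBSO)-4-(TBSOCH2)-7β-[(trimethylsilyl)ethynyl]cycloocta-1(8),4-diene; 18 prop-2-en-1-yl but-2-ynoate
Product: 21 prop-2-en-1-yl (1(10)E,4Z)-3β,6α-bis(TBSO)-4-(TBSOCH2)-10-methyl-8-oxo-7β-[(trimethylsilyl)ethynyl]cyclodeca-1(10),4-diene-9-carboxylate, via bicyclic cyclobutene 19 (not isolated), via ten-ring dienol ether 20 (not isolated)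
Conditions: HN(SO2CF3)2 (5 mol %), CH2Cl2, −78 → −40 °C; then toluene, 60 °C; then 10 % aq. citric acid, THF, 0 °C
Reagents that add atoms: none
Why: Triflimide generates a silyl triflimide Lewis acid that activates ynoate 18; the enol ether carbon C1 adds to the β-carbon (C10) in a Mukaiyama–Michael step and the allenoate carbon C9 closes onto the C8 oxocarbenium ion (4-exo-trig) to give the cis-fused 1-silyloxybicyclo[6.2.0]dec-9-ene 19. On warming, this strained donor–acceptor cyclobutene should undergo thermal conrotatory 4π ring opening of the C8–C1 bond, which is the ring expansion from eight to ten members; no ring is closed in this stage. The closest known reaction type is the two-carbon ring expansion of cycloalkanone silyl enol ethers or enamines with propiolates through bicyclo[n.2.0] cyclobutenes. The transient stereocentres C8 and C1 are lost again, so the only stereochemical issue is the C1=C10 geometry: the silyloxy donor on C8 rotates outward (torquoselectivity), which with the cis ring fusion forces H-1 inward and C2 outward, i.e. the E olefin, while the C8=C9 enol ether geometry vanishes on hydrolysis. Site selectivity (C1, not C7) is fixed by the kinetic enol ether 15, and the cis C4=C5 olefin inherited from the eight-membered ring, flanked by allylic C–O bonds, is not nucleophilic enough to compete. Mild aqueous acid then cleaves only the vinylogous silyl ester to give β-keto ester 21 (C9 epimers and enol) with the other silyl groups in place.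

Step 11
Reactants: 21 prop-2-en-1-yl (1(10)E,4Z)-3β,6α-bis(TBSO)-4-(TBSOCH2)-10-methyl-8-oxo-7β-[(trimethylsilyl)ethynyl]cyclodeca-1(10),4-diene-9-carboxylate
Product: 22 (1(10)E,4Z)-3β,6α-bis(TBSO)-4-(TBSOCH2)-10-methyl-7β-[(trimethylsilyl)ethynyl]cyclodeca-1(10),4-dien-8-one
Conditions: Pd(PPh3)4 (5 mol %), morpholine, THF, rt
Reagents that add atoms: none
Why: Tsuji–Trost-type deallylation: zerovalent palladium ionises the allyl ester, morpholine captures the allyl group and the β-keto acid loses CO2 at room temperature, the enol being protonated at C9 so that the E C1=C10 olefin should stay out of conjugation.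

Step 12
Reactants: 22 (1(10)E,4Z)-3β,6α-bis(TBSO)-4-(TBSOCH2)-10-methyl-7β-[(trimethylsilyl)ethynyl]cyclodeca-1(10),4-dien-8-one
Product: 24 (1(10)E,4Z)-3β,6α-bis(TBSO)-4-(TBSOCH2)-7β-ethynyl-10-methylcyclodeca-1(10),4-dien-8β-ol, via silylalkyne alcohol 23 (not isolated)
Conditions: (S)-1-methyl-3,3-diphenyltetrahydro-1H,3H-pyrrolo[1,2-c][1,3,2]oxazaborole (20 mol %), catecholborane, toluene, −78 °C; then MeOH, K2CO3, rt
Reagents that add atoms: none
Why: Corey–Bakshi–Shibata reduction with the (S)-oxazaborolidine should treat the branched C7 side as the large and the C9 methylene as the small group and so give the 8R (8β) alcohol, after which methanolic carbonate cleaves only the C(sp)–Si bond (protodesilylation) and leaves the silyl ethers.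

Step 13
Reactants: 24 (1(10)E,4Z)-3β,6α-bis(TBSO)-4-(TBSOCH2)-7β-ethynyl-10-methylcyclodeca-1(10),4-dien-8β-ol; 25 (2S)-2-methylbutanoic acid
Product: 26 (1(10)E,4Z)-3β,6α-bis(TBSO)-4-(TBSOCH2)-7β-ethynyl-10-methylcyclodeca-1(10),4-dien-8β-yl (2S)-2-methylbutanoate
Conditions: 1-ethyl-3-(3-dimethylaminopropyl)carbodiimide hydrochloride, 4-(dimethylamino)pyridine, CH2Cl2, 0 °C → rt
Reagents that add atoms: none
Why: Steglich esterification acylates the single free hydroxyl with retention at C8 and should not erode the S configuration of the acid, which is taken from commercial (S)-2-methylbutanoic acid.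

Step 14
Reactants: 26 (1(10)E,4Z)-3β,6α-bis(TBSO)-4-(TBSOCH2)-7β-ethynyl-10-methylcyclodeca-1(10),4-dien-8β-yl (2S)-2-methylbutanoate
Product: 27 (1(10)E,4Z)-7β-ethynyl-3β,6α-dihydroxy-4-(hydroxymethyl)-10-methylcyclodeca-1(10),4-dien-8β-yl (2S)-2-methylbutanoate
Conditions: HF·pyridine, pyridine, THF, 0 °C → rt
Reagents that add atoms: none
Why: Fluoride-mediated cleavage of the three silyl ethers with pyridine-buffered HF·pyridine should leave the ester, the terminal alkyne and the acid-sensitive 1,5-diene intact.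

Step 15
Reactants: 27 (1(10)E,4Z)-7β-ethynyl-3β,6α-dihydroxy-4-(hydroxymethyl)-10-methylcyclodeca-1(10),4-dien-8β-yl (2S)-2-methylbutanoate
Product: 28 3β,15-dihydroxy-8β-[(2S)-2-methylbutanoyloxy]germacra-1(10)E,4Z,11(13)-trien-12,6α-olide
Conditions: PdCl2 (10 mol %), thiourea (10 mol %), CO (1 atm), acetone, 50 °C
Reagents that add atoms: carbon monoxide, [C-]#[O+]
Why: Palladium-catalysed cyclocarbonylation of a homopropargylic alcohol: the alkoxycarbonylpalladium species formed at the C6 oxygen should add syn across the alkyne (5-exo-dig) and protonolysis releases the α-methylene-γ-butyrolactone, whose trans ring fusion is already fixed by the trans C6–O/C7–C11 pair.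

Step 16
Reactants: 28 3β,15-dihydroxy-8β-[(2S)-2-methylbutanoyloxy]germacra-1(10)E,4Z,11(13)-trien-12,6α-olide
Product: 29 1β,10α-epoxy-3β,15-dihydroxy-8β-[(2S)-2-methylbutanoyloxy]germacra-4Z,11(13)-dien-12,6α-olide (CNP0267576.2)
Conditions: mCPBA, NaHCO3, CH2Cl2, 0 °C
Reagents that add atoms: 3-chloroperoxybenzoic acid (mCPBA), OOC(=O)c1cccc(Cl)c1
Why: Prilezhaev epoxidation should go to the electron-rich 1(10) olefin and not to the C4=C5 bond deactivated by three allylic C–O bonds or to the enoate, and peripheral attack on the E olefin in the preferred conformer with C14 on the β face, as in peracid epoxidations of related 1(10)E-germacranolides, should give the 1β,10α (1R,10R) epoxide.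

**Compound list**
1 | 1,4-dioxaspiro[4.5]dec-6-en-8-one | O=C1C=CC2(CC1)OCCO2 | starting material
2 | ethynyl(trimethyl)silane | C#C[Si](C)(C)C | starting material
3 | dimethyl[(trimethylsilyl)ethynyl]alane (not isolated) | C[Al](C)C#C[Si](C)(C)C | intermediate
4 | dimethylaluminium (6R)-6-[(trimethylsilyl)ethynyl]-1,4-dioxaspiro[4.5]dec-7-en-8-olate (not isolated) | C1COC2(O1)CCC(O[Al](C)C)=C[C@@H]2C#C[Si](C)(C)C | intermediate
5 | tert-butyl(dimethyl){[(6R)-6-[(trimethylsilyl)ethynyl]-1,4-dioxaspiro[4.5]dec-7-en-8-yl]oxy}silane (six-membered enol ether C3=C6, 7β-alkynyl) | C1COC2(O1)CCC(O[Si](C)(C)C(C)(C)C)=C[C@@H]2C#C[Si](C)(C)C | intermediate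
6 | methyl prop-2-ynoate | C#CC(=O)OC | starting material
7 | cis-fused bicyclo[4.2.0]oct-7-ene: cyclobutene C3(OTBS)–C4(CO2Me)=C5H–C6H on the six-membered ring of 5, new C6–C5 bond anti to the 7β-alkynyl group (not isolated; either cis-fused isomer converges) | C1COC2(O1)CC[C@@]3(O[Si](C)(C)C(C)(C)C)C(C(=O)OC)=C[C@H]3[C@@H]2C#C[Si](C)(C)C | intermediate
8 | methyl 3-oxo-8,8-ethylenedioxy-7β-[(trimethylsilyl)ethynyl]cyclooct-5-ene-4-carboxylate (ring-cis C5=C6; C4 epimers and enol) | C1COC2(O1)CCC(=O)C(C(=O)OC)/C=C\[C@@H]2C#C[Si](C)(C)C | intermediate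
9 | methyl 3-(TBSO)-8,8-ethylenedioxy-7β-[(trimethylsilyl)ethynyl]cycloocta-3,5-diene-4-carboxylate (both ring olefins cis; not isolated) | C1COC2(O1)CC/C(O[Si](C)(C)C(C)(C)C)=C(C(=O)OC)\C=C/[C@@H]2C#C[Si](C)(C)C | intermediate
10 | methyl 6α-hydroxy-3-oxo-8,8-ethylenedioxy-7β-[(trimethylsilyl)ethynyl]cyclooct-4-ene-4-carboxylate (ring-cis C4=C5; 6-OH trans to the alkynyl group) | C1COC2(O1)CCC(=O)/C(C(=O)OC)=C\[C@@H](O)[C@@H]2C#C[Si](C)(C)C | intermediate
11 | methyl 3β,6α-dihydroxy-8,8-ethylenedioxy-7β-[(trimethylsilyl)ethynyl]cyclooct-4-ene-4-carboxylate (3S) | C1COC2(O1)CC[C@H](O)/C(C(=O)OC)=C\[C@@H](O)[C@@H]2C#C[Si](C)(C)C | intermediate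
12 | 4-(hydroxymethyl)-8,8-ethylenedioxy-7β-[(trimethylsilyl)ethynyl]cyclooct-4-ene-3β,6α-diol (4Z) | C1COC2(O1)CC[C@H](O)/C(CO)=C\[C@@H](O)[C@@H]2C#C[Si](C)(C)C | intermediate
13 | 3β,6α-bis(TBSO)-4-(TBSOCH2)-8,8-ethylenedioxy-7β-[(trimethylsilyl)ethynyl]cyclooct-4-ene | C1COC2(O1)CC[C@H](O[Si](C)(C)C(C)(C)C)/C(CO[Si](C)(C)C(C)(C)C)=C\[C@@H](O[Si](C)(C)C(C)(C)C)[C@@H]2C#C[Si](C)(C)C | intermediate
14 | 3β,6α-bis(TBSO)-4-(TBSOCH2)-7β-[(trimethylsilyl)ethynyl]cyclooct-4-en-8-one | O=C1CC[C@H](O[Si](C)(C)C(C)(C)C)/C(CO[Si](C)(C)C(C)(C)C)=C\[C@@H](O[Si](C)(C)C(C)(C)C)[C@@H]1C#C[Si](C)(C)C | intermediate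
15 | 3β,6α,8-tris(TBSO)-4-(TBSOCH2)-7β-[(trimethylsilyl)ethynyl]cycloocta-1(8),4-diene (enol ether C8=C1) | C1\C=C(O[Si](C)(C)C(C)(C)C)/[C@@H](C#C[Si](C)(C)C)[C@H](O[Si](C)(C)C(C)(C)C)\C=C(CO[Si](C)(C)C(C)(C)C)/[C@H]1O[Si](C)(C)C(C)(C)C | intermediate
16 | but-2-ynoic acid | CC#CC(=O)O | starting material
17 | 3-bromoprop-1-ene | C=CCBr | starting material
18 | prop-2-en-1-yl but-2-ynoate | CC#CC(=O)OCC=C | intermediate
19 | cis-fused bicyclo[6.2.0]dec-9-ene: cyclobutene C8(OTBS)–C9(CO2allyl)=C10(CH3)–C1H on the eight-membered ring of 15, new bonds anti to the 7β-alkynyl group (not isolated; either cis-fused isomer converges) | C1[C@@H]2C(C)=C(C(=O)OCC=C)[C@]2(O[Si](C)(C)C(C)(C)C)[C@@H](C#C[Si](C)(C)C)[C@H](O[Si](C)(C)C(C)(C)C)\C=C(CO[Si](C)(C)C(C)(C)C)/[C@H]1O[Si](C)(C)C(C)(C)C | intermediate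
20 | prop-2-en-1-yl (1(10)E,4Z)-3β,6α,8-tris(TBSO)-4-(TBSOCH2)-10-methyl-7β-[(trimethylsilyl)ethynyl]cyclodeca-1(10),4,8-triene-9-carboxylate (not isolated) | C1/C=C(C)/C(C(=O)OCC=C)=C(O[Si](C)(C)C(C)(C)C)\[C@@H](C#C[Si](C)(C)C)[C@H](O[Si](C)(C)C(C)(C)C)\C=C(CO[Si](C)(C)C(C)(C)C)/[C@H]1O[Si](C)(C)C(C)(C)C | intermediate
21 | prop-2-en-1-yl (1(10)E,4Z)-3β,6α-bis(TBSO)-4-(TBSOCH2)-10-methyl-8-oxo-7β-[(trimethylsilyl)ethynyl]cyclodeca-1(10),4-diene-9-carboxylate (C9 epimers and enol) | C1/C=C(C)/C(C(=O)OCC=C)C(=O)[C@@H](C#C[Si](C)(C)C)[C@H](O[Si](C)(C)C(C)(C)C)\C=C(CO[Si](C)(C)C(C)(C)C)/[C@H]1O[Si](C)(C)C(C)(C)C | intermediate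
22 | (1(10)E,4Z)-3β,6α-bis(TBSO)-4-(TBSOCH2)-10-methyl-7β-[(trimethylsilyl)ethynyl]cyclodeca-1(10),4-dien-8-one | C1/C=C(C)/CC(=O)[C@@H](C#C[Si](C)(C)C)[C@H](O[Si](C)(C)C(C)(C)C)\C=C(CO[Si](C)(C)C(C)(C)C)/[C@H]1O[Si](C)(C)C(C)(C)C | intermediate
23 | (1(10)E,4Z)-3β,6α-bis(TBSO)-4-(TBSOCH2)-10-methyl-7β-[(trimethylsilyl)ethynyl]cyclodeca-1(10),4-dien-8β-ol (not isolated) | C1/C=C(C)/C[C@@H](O)[C@@H](C#C[Si](C)(C)C)[C@H](O[Si](C)(C)C(C)(C)C)\C=C(CO[Si](C)(C)C(C)(C)C)/[C@H]1O[Si](C)(C)C(C)(C)C | intermediate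
24 | (1(10)E,4Z)-3β,6α-bis(TBSO)-4-(TBSOCH2)-7β-ethynyl-10-methylcyclodeca-1(10),4-dien-8β-ol (8R) | C1/C=C(C)/C[C@@H](O)[C@@H](C#C)[C@H](O[Si](C)(C)C(C)(C)C)\C=C(CO[Si](C)(C)C(C)(C)C)/[C@H]1O[Si](C)(C)C(C)(C)C | intermediate
25 | (2S)-2-methylbutanoic acid | CC[C@H](C)C(=O)O | starting material
26 | (1(10)E,4Z)-3β,6α-bis(TBSO)-4-(TBSOCH2)-7β-ethynyl-10-methylcyclodeca-1(10),4-dien-8β-yl (2S)-2-methylbutanoate | C1/C=C(C)/C[C@@H](OC(=O)[C@@H](C)CC)[C@@H](C#C)[C@H](O[Si](C)(C)C(C)(C)C)\C=C(CO[Si](C)(C)C(C)(C)C)/[C@H]1O[Si](C)(C)C(C)(C)C | intermediate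
27 | (1(10)E,4Z)-7β-ethynyl-3β,6α-dihydroxy-4-(hydroxymethyl)-10-methylcyclodeca-1(10),4-dien-8β-yl (2S)-2-methylbutanoate | C1/C=C(C)/C[C@@H](OC(=O)[C@@H](C)CC)[C@@H](C#C)[C@H](O)\C=C(CO)/[C@H]1O | intermediate
28 | 3β,15-dihydroxy-8β-[(2S)-2-methylbutanoyloxy]germacra-1(10)E,4Z,11(13)-trien-12,6α-olide | C1/C=C(C)/C[C@@H](OC(=O)[C@@H](C)CC)[C@H]2C(=C)C(=O)O[C@@H]2\C=C(CO)/[C@H]1O | intermediate
29 | 1β,10α-epoxy-3β,15-dihydroxy-8β-[(2S)-2-methylbutanoyloxy]germacra-4Z,11(13)-dien-12,6α-olide (CNP0267576.2; 1R,3S,6R,7R,8R,10R,2'S) | C=C1C(=O)O[C@@H]2/C=C(/CO)[C@@H](O)C[C@H]3O[C@]3(C)C[C@@H](OC(=O)[C@@H](C)CC)[C@@H]12 | target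

**Step count**
Total: 16 steps. Longest linear sequence: 15 steps (steps 1–8 and 10–16; step 9 makes the ynoate separately).

**Steps most likely to fail**

(a) Step 10. The β-methyl ynoate may react too slowly with the hindered enol ether, or the silyl group may be lost after the Michael step so that an open-chain adduct forms and the four-membered ring never closes. The same bicyclic ring system would then be built with a ketene. From 15, [2+2] cycloaddition with dichloroketene (Cl3CCOCl, Zn–Cu couple, Et2O) gives the dichlorocyclobutanone F1. Zn/AcOH removes the chlorines to give the cyclobutanone F2. KN(SiMe3)2 and PhNTf2 at −78 °C give the cyclobutenyl triflate F3, and Me2CuLi couples it to the methylcyclobutene F4. Warming in toluene opens F4 by the same donor-outward conrotation to the ten-membered silyl dienol ether F5. Buffered HF·pyridine then gives ketone 22, where the route is rejoined; step 11 is no longer needed.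

(b) Step 15. The catalytic amount of acid that the cyclocarbonylation generates may trigger transannular cyclisation of the 1,5-diene, or the allylic hydroxyls may be ionised. The lactone carbon would then be introduced under basic conditions. From 27, molybdenum-catalysed α-selective hydrostannation (Bu3SnH, Mo(CO)3(CNtBu)3) gives the internal vinylstannane F6. Iododestannylation (I2, CH2Cl2, −78 °C) gives the vinyl iodide F7. Carbonylative lactonisation (Pd(PPh3)4, CO, Et3N, MeCN, 50 °C) closes onto the C6 hydroxyl and gives 28.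

(c) Step 3. The peracid may attack the enol ether bond, or the facial selectivity at C6 next to the slender alkynyl group may be poor. The oxygen would then be delivered by cycloaddition. From 8, silylation to 9 as before, then singlet oxygen (O2, hν, 5,10,15,20-tetraphenylporphyrin, CH2Cl2, −78 °C) adds across C3 and C6 of the cis,cis-diene on the face away from the alkynyl group and gives the endoperoxide F8. Thiourea reduces the O–O bond and HF·pyridine releases the C3 ketone, giving 10.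

Further compounds
F1 | step 10 | cis-fused 2,2-dichloro-3-(TBSO)cyclobutanone C8(OTBS)–C9Cl2–C10(=O)–C1H on the eight-membered ring of 15 | C1[C@@H]2C(=O)C(Cl)(Cl)[C@]2(O[Si](C)(C)C(C)(C)C)[C@@H](C#C[Si](C)(C)C)[C@H](O[Si](C)(C)C(C)(C)C)\C=C(CO[Si](C)(C)C(C)(C)C)/[C@H]1O[Si](C)(C)C(C)(C)C
F2 | step 10 | cis-fused 3-(TBSO)cyclobutanone C8(OTBS)–C9H2–C10(=O)–C1H | C1[C@@H]2C(=O)C[C@]2(O[Si](C)(C)C(C)(C)C)[C@@H](C#C[Si](C)(C)C)[C@H](O[Si](C)(C)C(C)(C)C)\C=C(CO[Si](C)(C)C(C)(C)C)/[C@H]1O[Si](C)(C)C(C)(C)C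
F3 | step 10 | cyclobutenyl triflate C8(OTBS)–C9H=C10(OTf)–C1H | C1[C@@H]2C(OS(=O)(=O)C(F)(F)F)=C[C@]2(O[Si](C)(C)C(C)(C)C)[C@@H](C#C[Si](C)(C)C)[C@H](O[Si](C)(C)C(C)(C)C)\C=C(CO[Si](C)(C)C(C)(C)C)/[C@H]1O[Si](C)(C)C(C)(C)C
F4 | step 10 | methylcyclobutene C8(OTBS)–C9H=C10(CH3)–C1H | C1[C@@H]2C(C)=C[C@]2(O[Si](C)(C)C(C)(C)C)[C@@H](C#C[Si](C)(C)C)[C@H](O[Si](C)(C)C(C)(C)C)\C=C(CO[Si](C)(C)C(C)(C)C)/[C@H]1O[Si](C)(C)C(C)(C)C
F5 | step 10 | (1(10)E,4Z)-3β,6α,8-tris(TBSO)-4-(TBSOCH2)-10-methyl-7β-[(trimethylsilyl)ethynyl]cyclodeca-1(10),4,8-triene | C1/C=C(C)/C=C(O[Si](C)(C)C(C)(C)C)\[C@@H](C#C[Si](C)(C)C)[C@H](O[Si](C)(C)C(C)(C)C)\C=C(CO[Si](C)(C)C(C)(C)C)/[C@H]1O[Si](C)(C)C(C)(C)C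
F6 | step 15 | 7β-[1-(tributylstannyl)ethenyl] analogue of 27 | C1/C=C(C)/C[C@@H](OC(=O)[C@@H](C)CC)[C@@H](C(=C)[Sn](CCCC)(CCCC)CCCC)[C@H](O)\C=C(CO)/[C@H]1O
F7 | step 15 | 7β-(1-iodoethenyl) analogue of 27 | C1/C=C(C)/C[C@@H](OC(=O)[C@@H](C)CC)[C@@H](C(=C)I)[C@H](O)\C=C(CO)/[C@H]1O
F8 | step 3 | 3,6-endoperoxide of 9 (peroxide bridge on the face opposite the alkynyl group) | C1COC2(O1)CC[C@@]3(O[Si](C)(C)C(C)(C)C)OO[C@H](C=C3C(=O)OC)[C@@H]2C#C[Si](C)(C)C
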